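The cyclohexenone ring (C1 carbonyl, C2=C3 alkene, C4 methylene, C5 carbinol carbon, C6 methylene) is cut at C1–C2 and C1–C6. This leaves carbon monoxide and a five-carbon unit that closes to a cyclopropane through C4–C6. The key step reverses this: an iron-mediated carbonylative [5+1] ring expansion of a (1R,2R)-1-silyloxy-1-nonadecyl-2-vinylcyclopropane (ring C4, C5, C6; vinyl C3=C2, cis to the silyloxy group) opens C4–C6 and forms both bonds to C1 in one operation. The C5 stereocentre, set earlier by an asymmetric Simmons–Smith reaction, is untouched. Alkene migration and desilylation finish the synthesis.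

Key step: step 7

Remark: ring atoms keep the labels C1–C6 of the target throughout. The descriptor at C5 changes along the route only because the priorities of its neighbours change, not its geometry. The dioxaborolane ligand and Fe(CO)5 are taken as commercial.

Step 1
Reactants: 1 eicosanoic acid; 2 Meldrum's acid (2,2-dimethyl-1,3-dioxane-4,6-dione)
Product: 4 methyl 3-oxodocosanoate, via eicosanoyl Meldrum's acid 3 (not isolated)
Conditions: DCC, DMAP, CH2Cl2, 0 °C to rt; filter, concentrate; MeOH, reflux
Reagents that add atoms: methanol, CO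
Why: Carbodiimide-mediated C-acylation of Meldrum's acid followed by methanolysis with loss of acetone and CO2 is the standard Meldrum's acid route from a fatty acid to its β-keto ester.

Step 2
Reactants: 4 methyl 3-oxodocosanoate
Product: 5 methyl (Z)-3-{[tert-butyl(dimethyl)silyl]oxy}docos-2-enoate
Conditions: NaH, THF, 0 °C; TBSCl, 0 °C to rt
Reagents that add atoms: tert-butyldimethylsilyl chloride, CC(C)(C)[Si](C)(C)Cl
Why: O-Silylation of the sodium enolate, in which sodium bridges both oxygens, should give the (Z)-silyl enol ether (silyloxy cis to the ester) by analogy with Z-selective enol phosphate formation from β-keto esters under the same chelating conditions, and the geometry is to be confirmed by NOE because it decides the configuration set in step 4.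

Step 3
Reactants: 5 methyl (Z)-3-{[tert-butyl(dimethyl)silyl]oxy}docos-2-enoate
Product: 6 (Z)-3-{[tert-butyl(dimethyl)silyl]oxy}docos-2-en-1-ol
Conditions: i-Bu2AlH (2.3 equiv), CH2Cl2, −78 °C; aq potassium sodium tartrate
Reagents that add atoms: none
Why: 1,2-Hydride reduction of the enoate to the allylic alcohol at low temperature with a neutral work-up should leave the silyl enol ether and its geometry intact.

Step 4
Reactants: 6 (Z)-3-{[tert-butyl(dimethyl)silyl]oxy}docos-2-en-1-ol; 7 diiodomethane
Product: 8 [(1R,2R)-2-{[tert-butyl(dimethyl)silyl]oxy}-2-nonadecylcyclopropyl]methanol (silyloxy and hydroxymethyl cis)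
Conditions: Et2Zn, CH2I2, DME, CH2Cl2, −10 °C; then 6 and (4R,5R)-2-butyl-N,N,N′,N′-tetramethyl-1,3,2-dioxaborolane-4,5-dicarboxamide (1.2 equiv), −10 °C to rt; aq NH4Cl
Reagents that add atoms: diiodomethane (7), ICI
Why: In this dioxaborolane-directed asymmetric Simmons–Smith cyclopropanation the alkoxide bound to the chiral boronate directs CH2 from Zn(CH2I)2 to one alkene face; the (4R,5R)-ligand, which gives (S,S)-products from (E)-allylic alcohols, should attack the face of the (Z)-enol ether that makes C5 (R) and C4 (R), with silyloxy and hydroxymethyl cis by stereospecific syn addition.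

Step 5
Reactants: 8 [(1R,2R)-2-{[tert-butyl(dimethyl)silyl]oxy}-2-nonadecylcyclopropyl]methanol
Product: 9 (1S,2R)-2-{[tert-butyl(dimethyl)silyl]oxy}-2-nonadecylcyclopropane-1-carbaldehyde
Conditions: Dess–Martin periodinane, pyridine, CH2Cl2, 0 °C
Reagents that add atoms: none
Why: Dess–Martin oxidation under pyridine buffer should convert the primary alcohol into the aldehyde without the acid that could open this donor–acceptor cyclopropane, and it touches no stereocentre.

Step 6
Reactants: 9 (1S,2R)-2-{[tert-butyl(dimethyl)silyl]oxy}-2-nonadecylcyclopropane-1-carbaldehyde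
Product: 10 tert-butyl{[(1R,2R)-2-ethenyl-1-nonadecylcyclopropyl]oxy}dimethylsilane (vinyl cis to the silyloxy group)
Conditions: Ph3PCH3Br, KN(SiMe3)2, THF, 0 °C; then 9, −78 °C to 0 °C
Reagents that add atoms: methyltriphenylphosphonium bromide, C[P+](c1ccccc1)(c1ccccc1)c1ccccc1.[Br-]
Why: Wittig methylenation with Ph3P=CH2 at low temperature should convert the aldehyde into the vinyl group faster than the weakly acidic cyclopropyl C–H is removed, as is known for 2-silyloxycyclopropanecarbaldehydes.

Step 7
Reactants: 10 tert-butyl{[(1R,2R)-2-ethenyl-1-nonadecylcyclopropyl]oxy}dimethylsilane; 11 carbon monoxide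
Product: 12 (R)-5-{[tert-butyl(dimethyl)silyl]oxy}-5-nonadecylcyclohex-3-en-1-one
Conditions: Fe(CO)5 (1.5 equiv), CO (1 atm), hν (medium-pressure mercury lamp, Pyrex), i-PrOH–hexane, rt; air, filtration through silica
Reagents that add atoms: carbon monoxide (11), [C-]#[O+]
Why: Photolysis of Fe(CO)5 gives Fe(CO)4, which binds the vinyl group (C2=C3) and inserts into the adjacent, less substituted cyclopropane bond C4–C6 to give a ferracycle with a σ-bond to C6 and an η3-allyl over C2–C4; CO then migrates into the Fe–C6 bond, reductive elimination joins the acyl carbon C1 to C2, and Fe(CO)5 is re-formed by uptake of CO, so the net change is addition of one CO. The closest known reaction type is the Fe(CO)5-mediated carbonylation of 2-substituted alkenylcyclopropanes to 5-substituted cyclohexenones, a formal [5+1] cycloaddition that also runs under monovalent rhodium catalysis. The six-membered ring is closed by acyl–allyl reductive elimination at the metal (C1–C2) after insertion has made C1–C6, so both new bonds arise inside one metallacycle. No stereocentre is created: C4 becomes trigonal and C5 keeps all four of its bonds, so the configuration fixed on the cyclopropane is carried over unchanged. The selectivity needed is regiochemical, cleavage of C4–C6 and not of C4–C5, and it should be secured by the fully substituted C5, whose silyloxy group lies on the same side as the vinyl group and shields that bond, while a bond from iron to a tertiary carbon would be far more crowded. Because C5 bears no hydrogen the σ-alkyl cannot collapse to a diene by β-hydride elimination, and because the nonadecyl chain is trans to the vinyl group no homodienyl 1,5-hydrogen shift can compete.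

Step 8
Reactants: 12 (R)-5-{[tert-butyl(dimethyl)silyl]oxy}-5-nonadecylcyclohex-3-en-1-one
Product: 13 (S)-5-{[tert-butyl(dimethyl)silyl]oxy}-5-nonadecylcyclohex-2-en-1-one
Conditions: RhCl3·3H2O (5 mol %), EtOH–THF, 50 °C
Reagents that add atoms: none
Why: Transition-metal-catalysed alkene isomerisation through an η3-allyl rhodium hydride formed at the doubly activated C2–H should move the C3=C4 alkene into the thermodynamically favoured conjugated C2=C3 position without base, so that E1cB loss of the β-silyloxy group and aromatisation are avoided (any 13 already formed in step 7 is simply carried along).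

Step 9
Reactants: 13 (S)-5-{[tert-butyl(dimethyl)silyl]oxy}-5-nonadecylcyclohex-2-en-1-one
Product: 14 (S)-5-hydroxy-5-nonadecylcyclohex-2-en-1-one (target)
Conditions: HF·pyridine, pyridine, THF, 0 °C to rt (polyethylene vessel); aq NaHCO3
Reagents that add atoms: none
Why: Fluoride-mediated desilylation with pyridine-buffered HF·pyridine should cleave the tertiary silyl ether under near-neutral conditions that trigger neither retro-aldol cleavage nor dehydration of the β-hydroxy enone, and C5 is not involved.

Compound list
1 | eicosanoic acid | CCCCCCCCCCCCCCCCCCCC(O)=O | starting material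
2 | Meldrum's acid (2,2-dimethyl-1,3-dioxane-4,6-dione) | CC1(C)OC(=O)CC(=O)O1 | starting material
3 | eicosanoyl Meldrum's acid, enol form: 5-(1-hydroxyicosylidene)-2,2-dimethyl-1,3-dioxane-4,6-dione | CCCCCCCCCCCCCCCCCCCC(O)=C1C(=O)OC(C)(C)OC1=O | intermediate (not isolated)
4 | methyl 3-oxodocosanoate | CCCCCCCCCCCCCCCCCCCC(=O)CC(=O)OC | intermediate
5 | methyl (Z)-3-{[tert-butyl(dimethyl)silyl]oxy}docos-2-enoate | CCCCCCCCCCCCCCCCCCC/C(O[Si](C)(C)C(C)(C)C)=C/C(=O)OC | intermediate
6 | (Z)-3-{[tert-butyl(dimethyl)silyl]oxy}docos-2-en-1-ol | CCCCCCCCCCCCCCCCCCC/C(O[Si](C)(C)C(C)(C)C)=C/CO | intermediate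
7 | diiodomethane | ICI | starting material
8 | [(1R,2R)-2-{[tert-butyl(dimethyl)silyl]oxy}-2-nonadecylcyclopropyl]methanol | CCCCCCCCCCCCCCCCCCC[C@]1(O[Si](C)(C)C(C)(C)C)[C@@H](CO)C1 | intermediate
9 | (1S,2R)-2-{[tert-butyl(dimethyl)silyl]oxy}-2-nonadecylcyclopropane-1-carbaldehyde | CCCCCCCCCCCCCCCCCCC[C@]1(O[Si](C)(C)C(C)(C)C)[C@@H](C=O)C1 | intermediate
10 | tert-butyl{[(1R,2R)-2-ethenyl-1-nonadecylcyclopropyl]oxy}dimethylsilane | CCCCCCCCCCCCCCCCCCC[C@]1(O[Si](C)(C)C(C)(C)C)[C@@H](C=C)C1 | intermediate
11 | carbon monoxide | [C-]#[O+] | starting material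
12 | (R)-5-{[tert-butyl(dimethyl)silyl]oxy}-5-nonadecylcyclohex-3-en-1-one | CCCCCCCCCCCCCCCCCCC[C@]1(O[Si](C)(C)C(C)(C)C)C=CCC(=O)C1 | intermediate
13 | (S)-5-{[tert-butyl(dimethyl)silyl]oxy}-5-nonadecylcyclohex-2-en-1-one | CCCCCCCCCCCCCCCCCCC[C@]1(O[Si](C)(C)C(C)(C)C)CC=CC(=O)C1 | intermediate
14 | (S)-5-hydroxy-5-nonadecylcyclohex-2-en-1-one | CCCCCCCCCCCCCCCCCCC[C@]1(O)CC=CC(=O)C1 | target

Total step count: 9. Longest linear sequence: 9 steps (1 to 14).

Steps most likely to fail

Step 7. Iron may insert into the C4–C5 bond, which the silyloxy donor weakens electronically, or the ferracycle may lose the silyloxy group by β-oxygen elimination or heterolytic ring opening, so that no cyclohexenone forms. The fallback builds the ring first and sets C5 afterwards; it sets out from 4 and comes back at 14.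
- Robinson annulation of 4 with methyl vinyl ketone (catalytic NaOMe in MeOH for the Michael addition, then pyrrolidine/AcOH for the aldol condensation) should give racemic methyl 2-nonadecyl-4-oxocyclohex-2-ene-1-carboxylate F1.
- Saponification and decarboxylation of this vinylogous β-keto ester (KOH, aq MeOH, reflux; then acid) should give 3-nonadecylcyclohex-2-en-1-one F2.
- Copper-catalysed enantioselective conjugate borylation ([Cu(MeCN)4]PF6, a chiral bisphosphine such as QuinoxP*, B2pin2, LiOt-Bu, DMSO, rt), a reaction known for 3-alkylcyclohexenones, should give (R)-3-nonadecyl-3-(4,4,5,5-tetramethyl-1,3,2-dioxaborolan-2-yl)cyclohexan-1-one F3. The ligand enantiomer is chosen to give this configuration.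
- Oxidation with retention (NaBO3·4H2O, THF–H2O) should give (S)-3-hydroxy-3-nonadecylcyclohexan-1-one F4.
- Dehydrogenation with IBX and 4-methoxypyridine N-oxide in DMSO at rt can only introduce the C2=C3 alkene, because C5 carries no hydrogen, and so should deliver 14.

Step 4. Methylene delivery may be poorly face-selective or slow for a trisubstituted silyl enol ether, and zinc salts may cause silyl migration to the primary oxygen or cleavage of the enol ether. The fallback replaces asymmetric induction by resolution; it sets out from 6 and comes back at 8.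
- Cyclopropanation of 6 without the chiral ligand (Et2Zn, CH2I2, CH2Cl2, 0 °C, hydroxyl-directed) should give the racemic cis alcohol, that is 8 together with its enantiomer [(1S,2S)-2-{[tert-butyl(dimethyl)silyl]oxy}-2-nonadecylcyclopropyl]methanol F5.
- Esterification with (S)-2-methoxy-2-phenylacetic acid (DCC, DMAP, CH2Cl2, 0 °C) should give two diastereomers: [(1R,2R)-2-{[tert-butyl(dimethyl)silyl]oxy}-2-nonadecylcyclopropyl]methyl (S)-2-methoxy-2-phenylacetate F6 and [(1S,2S)-2-{[tert-butyl(dimethyl)silyl]oxy}-2-nonadecylcyclopropyl]methyl (S)-2-methoxy-2-phenylacetate F7.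
- The two are separated by chromatography or crystallisation.
- Methanolysis of F6 (K2CO3, MeOH, rt) should return 8.

Step 8. Alkene migration may stall, or be overtaken by loss of silanol from the β-silyloxy ketone followed by aromatisation to the phenol. The fallback removes the alkene and reintroduces it regioselectively; it sets out from 12 and comes back at 13.
- Hydrogenation of 12 (H2, platinum on carbon, EtOAc) should give (S)-3-{[tert-butyl(dimethyl)silyl]oxy}-3-nonadecylcyclohexan-1-one F8.
- Kinetic enolisation away from the quaternary carbon (LiN(i-Pr)2, Me3SiCl, THF, −78 °C) should give tert-butyl(dimethyl){[(1S)-1-nonadecyl-3-(trimethylsilyloxy)cyclohex-3-en-1-yl]oxy}silane F9.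
- Saegusa–Ito oxidation (Pd(OAc)2, MeCN, rt) should then give 13.

Further compounds
F1 | step 7 | methyl 2-nonadecyl-4-oxocyclohex-2-ene-1-carboxylate (racemic) | CCCCCCCCCCCCCCCCCCCC1=CC(=O)CCC1C(=O)OC
F2 | step 7 | 3-nonadecylcyclohex-2-en-1-one | CCCCCCCCCCCCCCCCCCCC1=CC(=O)CCC1
F3 | step 7 | (R)-3-nonadecyl-3-(4,4,5,5-tetramethyl-1,3,2-dioxaborolan-2-yl)cyclohexan-1-one | CCCCCCCCCCCCCCCCCCC[C@]1(B2OC(C)(C)C(C)(C)O2)CCCC(=O)C1
F4 | step 7 | (S)-3-hydroxy-3-nonadecylcyclohexan-1-one | CCCCCCCCCCCCCCCCCCC[C@]1(O)CCCC(=O)C1
F5 | step 4 | [(1S,2S)-2-{[tert-butyl(dimethyl)silyl]oxy}-2-nonadecylcyclopropyl]methanol (enantiomer of 8, formed as the racemate with 8) | CCCCCCCCCCCCCCCCCCC[C@@]1(O[Si](C)(C)C(C)(C)C)[C@H](CO)C1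
F6 | step 4 | [(1R,2R)-2-{[tert-butyl(dimethyl)silyl]oxy}-2-nonadecylcyclopropyl]methyl (S)-2-methoxy-2-phenylacetate | CCCCCCCCCCCCCCCCCCC[C@]1(O[Si](C)(C)C(C)(C)C)[C@@H](COC(=O)[C@@H](OC)c2ccccc2)C1
F7 | step 4 | [(1S,2S)-2-{[tert-butyl(dimethyl)silyl]oxy}-2-nonadecylcyclopropyl]methyl (S)-2-methoxy-2-phenylacetate | CCCCCCCCCCCCCCCCCCC[C@@]1(O[Si](C)(C)C(C)(C)C)[C@H](COC(=O)[C@@H](OC)c2ccccc2)C1
F8 | step 8 | (S)-3-{[tert-butyl(dimethyl)silyl]oxy}-3-nonadecylcyclohexan-1-one | CCCCCCCCCCCCCCCCCCC[C@]1(O[Si](C)(C)C(C)(C)C)CCCC(=O)C1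
F9 | step 8 | tert-butyl(dimethyl){[(1S)-1-nonadecyl-3-(trimethylsilyloxy)cyclohex-3-en-1-yl]oxy}silane | CCCCCCCCCCCCCCCCCCC[C@]1(O[Si](C)(C)C(C)(C)C)CCC=C(O[Si](C)(C)C)C1
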